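I have one next run to spend on this flask, and it can go to more Q, to a higher solubility of Z, or to faster dissolution of D.

D 0.057 M; Q 1.80 equiv; time 30 min

    D ⇌ Z, rate k1*(cs1 - [Z]) while solid is left; crystals form when [Z] > cs1 (cs1 = 39 mM, k1 = 0.28 s⁻¹)
    Z + Q → Z.Q (k2 = 0.13 M⁻¹ s⁻¹)
    2 Q → Q2 (k3 = 0.028 M⁻¹ s⁻¹)

- Z.Q at 30 min, in percent of the D charged
- the change that raises the amount of Z.Q at 30 min, in percent of the D charged most ("none" if none brings more than 2 percentage points) (north-east / south / east / none)
- amount of Z.Q at 30 min, in percent of the D charged, after south

**Supply first.** Dissolution has a half-time of 2.48 s, shorter than the 0.87 min half-life of Z in the product step at the charged amounts, so I spend nothing on dissolution. Solubility puts 68.4% of the charge within reach of the solution at once.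

**Break-even charge.** Each Z consumed costs one Q, and the self-reaction burns further Q alongside it, in proportion to Q over Z. One ratio of Q to Z therefore stays as it is while both are consumed: the product constant over that constant less twice the self-reaction constant. It comes to 1.76 equivalents, and I call it the break-even charge. In this scheme the ratio climbs above that value, and below it the ratio falls, so that Q becomes the limiting reagent. The flask's charge is 1.02 times the break-even charge.

**My reckoning.** On that line Q stays a fixed multiple of Z, so Z decays second-order. The share remaining is one over one plus the product constant times break-even charge times charged D times time, which at 30 min gives 4.09%, hence Z.Q 95.9%. This assumes all of D is dissolved from the start, which south allows with 78.0 mM against 57.0 mM. So I commit to that figure for south and to just below it for the flask. Doubled Q stands at twice break-even and can win back that remainder, so the run goes to Q.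

**The result.** The forecast says 95%, north-east and 96%, holding that “doubling solubility gains only about 1 point”. The flask gives 95.3% and south 96.1%, with gains of 4.4 percentage points for north-east, 0.83 points for south and 0.23 points for east. The flask's Q to Z reads 1.41 equivalents at 30.0 min, below break-even, and 0.746 at 300 min, so by these readings it runs on the falling side.

**Second flask.** The neighbour flask with 1.10 equiv of Q lies below break-even. If all of D were dissolved from the start, the same balance would put the Z left when Q is gone at one minus charge over break-even, raised to the break-even charge: 17.8% of D charged. That is a rough figure for this neighbour flask, whose solubility of 39.0 mM stands against 57.0 mM of D charged. The neighbour flask holds 21.2% of Z at 30.0 min, more than that figure, with 0.89% of its Q left and Z.Q at 78.8%.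

(The constants come from no measurement.)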